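**The task.** If you want to know whether beta or delta ends higher, start from the charges, the readings and the questions.

| flask | starting material | free catalyst | temperature | remark | time |
|---|---|---|---|---|---|
| spring | 0.050 M | 25 µM | −15 °C | run made earlier |  |
| autumn | 0.050 M | 100 µM | −2 °C | run made earlier |  |
| winter | 0.10 M | 50 µM | −15 °C | run made earlier |  |
| beta | 0.050 M | 50 µM | −10 °C |  | 25 min |
| delta | 0.050 M | 50 µM | 5 °C |  | 15 min |

| run | time / min | product / % |
|---|---|---|
| spring | 2.50 | 5.3 |
| spring | 8.00 | 13.9 |
| spring | 15.0 | 25.7 |
| spring | 20.0 | 33.0 |
| spring | 30.0 | 46.1 |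
| autumn | 1.00 | 21.5 |
| autumn | 3.00 | 55.9 |
| autumn | 6.00 | 80.1 |
| autumn | 8.00 | 83.5 |
| autumn | 12.0 | 88.0 |
| winter | 6.00 | 11.3 |
| winter | 15.0 | 29.7 |
| winter | 20.0 | 38.2 |
| winter | 25.0 | 46.0 |
| winter | 30.0 | 53.5 |

(standard deviation of a reading: 0.5 percentage points)

- which one finishes higher in amount of product, in percent of the starting material charged ("neither" within 2 percentage points) (beta / delta / neither)
- amount of product at the end, in percent of the starting material charged, beta
- amount of product at the end, in percent of the starting material charged, delta

- the numbers in the tables scatter with a standard deviation of 0.5 percentage points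
- a reading or a percentage of product counts all its forms, free or not

**Fast rung.** Beta and delta carry the same amount of starting material as spring and autumn, so I set aside winter, with twice that amount. Taken as pseudo-first-order in starting material, spring's last reading gives a rate constant of 0.0206 min⁻¹ and autumn's reading at 3.00 min gives one of 0.273 min⁻¹. Divided by c(free catalyst), these two readings give an activation energy of 53.6 kJ mol⁻¹. My reckoning then gives beta a rate constant of 0.0662 min⁻¹ and delta one of 0.248 min⁻¹. Call rate constant times time the dose. Beta's dose of 1.66 matches autumn's at 6.00 min, 1.64, where autumn read 80.1%, so I expect about that for beta.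

**Slow rung.** Autumn then lags its clock: between 8.00 min and 12.0 min the share missing from product shrinks at 0.0796 min⁻¹, slower than before. The tail half-life is the time in which that missing share halves late in a run. Warmed to delta's temperature with the same activation energy, and assumed independent of catalyst, it is 4.79 min, a loose reading from two points.

**The ladder.** Delta's clearing half-life, ln(2) over its rate constant, is 2.79 min; delta's tail half-life of 4.79 min is longer, and beta's clearing half-life of 10.5 min is longer still. By my reckoning delta reaches autumn's dose at 8.00 min after 8.79 min, and the tail then carries it to 93.3% at 15 min. So I name delta as the higher.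

**The forecast.** It names delta, with 78% for beta and 85% for delta, reasoning that delta “reaches its ceiling, probably a little lower when warmer”. My delta stands higher than the forecast's, and my beta does too.

**The outcome.** Delta finishes at 91.9% and beta at 77.6%, under this scheme:

    starting material + free catalyst → catalyst intermediate A (k = 194 M⁻¹ s⁻¹, Ea = 37.0 kJ mol⁻¹)
    catalyst intermediate A → catalyst intermediate B (k = 12.8 s⁻¹, Ea = 59.0 kJ mol⁻¹)
    catalyst intermediate B → free catalyst + product (k = 8.80 s⁻¹, Ea = 56.0 kJ mol⁻¹)
    starting material ⇌ dormant form (K = 0.960, k = 0.00344 s⁻¹, Ea = 76.0 kJ mol⁻¹, ΔH = −33.0 kJ mol⁻¹)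
    crystals ⇌ product, rate k5*(cs5 - [product]) while solid is left; crystals form when [product] > cs5 (solubility = 8.90 mM, k = 0.0425 s⁻¹)
    (constants at 5 °C)

At 15.0 min, delta's missing share stands as starting material 2.09% and dormant form 5.99%. The same flask read at 10 min gave 83.3%, and the tail half-life carries that reading to 91.9% at the end.

The runs come from a simulation for substances that don't exist, noise included.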